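**Retrosynthetic overview**

1. Feature (briarane numbering): the γ-lactone C7–O–C19(=O)–C17–C8 is fused to the ten-membered carbocycle C1–C10, and its tertiary C8 carbinol lies β to C19. The lactone is therefore the aldol adduct of a C7-bound propanoate and a C8 ring ketone, and C8–C17 is cut (tethered zinc enolate onto the ketone); C17–OH and the acyl groups follow.
2. The ten-membered 8-ketone comes from chromium-mediated C6–C7 closure of a (Z)-vinyl iodide onto a C7 aldehyde. The C7 ester is put on with inversion, and C8 travels as a PMB ether until it is oxidised.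
3. Both arms grow from the cyclohexene core by reagent-controlled (Z)-γ-alkoxyallylborations (C2/C3 and C9/C8) and one chelate-controlled alkenyl addition (C4).
4. The core (C1, C10–C14) comes from an enantioselective Diels–Alder reaction (bonds C1–C14 and C10–C11), then enone → 1,3-diene → cis-dihydroxylation (C11, C12).
5. Ring order: cyclohexene → temporary dioxolane → ten-membered ring → γ-lactone.

Key step: step 29

**Remarks (assumptions)**

- Briarane numbering is used for all intermediates; PMB = 4-methoxybenzyl, MOM = methoxymethyl, Ipc = isopinocampheyl from (+)-α-pinene.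
- Compounds 1, 2, 4, 16, 22, 23, 31 and 38 are taken as purchasable.
- C11 of adduct 6 (endo/exo) is left undefined in 6–9, because it becomes sp2 in step 7.
- The sense of induction in step 3 is assigned from the formyl C–H···O binding model for α-substituted enals; the antipodal catalyst is equally available should the sense be opposite.
- C3 carries MOM (not PMB) so that the C8 PMB ether can be removed alone in step 27.

**Route**

Step 1
Reactants: 1 2-[(4-methoxybenzyl)oxy]acetaldehyde; 2 2-(triphenylphosphoranylidene)propanal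
Product: 3 (E)-4-[(4-methoxybenzyl)oxy]-2-methylbut-2-enal
Conditions: toluene, 80 °C
Reagents that add atoms: none
Why: Wittig olefination with a stabilised α-methyl formyl ylide should give the E-enal (CHO trans to CH2OPMB), the geometry that later places C2 and C9 trans on the cyclohexene.

Step 2
Reactants: 4 pent-1-en-3-one
Product: 5 (Z)-3-(tert-butyldimethylsilyloxy)penta-1,3-diene
Conditions: TBSOTf, Et3N, Et2O, 0 °C
Reagents that add atoms: tert-butyldimethylsilyl triflate CC(C)(C)[Si](C)(C)OS(=O)(=O)C(F)(F)F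
Why: Soft enolisation (silyl triflate/amine) of the ethyl ketone gives the 2-silyloxy diene, mainly as the Z enol ether whose terminal methyl points outward so the s-cis conformation is accessible.

Step 3
Reactants: 3 (E)-enal; 5 silyloxy diene
Product: 6 Diels–Alder adduct (1S,10S): cyclohexene with C1 methyl and formyl (C2), C10 CH2OPMB (C9) trans to the formyl group, C11 methyl (epimers), C12 silyl enol ether (C12=C13)
Conditions: (R)-B-(o-tolyl)-diphenylprolinol-derived oxazaborolidine·Tf2NH (20 mol %), CH2Cl2, −78 → −40 °C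
Reagents that add atoms: none
Why: Catalytic enantioselective Diels–Alder reaction in which the 2-silyloxy group directs the "para" orientation (bonds C1–C14 and C10–C11), the E geometry is transferred suprafacially (C2 and C9 trans, Me-15 cis to C9), and the cationic oxazaborolidine should leave the si face of the enal α-carbon open, setting C1 and C10.

Step 4
Reactants: 6 Diels–Alder adduct
Product: 7 C2 primary alcohol
Conditions: NaBH4, EtOH/THF, 0 °C
Reagents that add atoms: none
Why: Borohydride reduces the neopentyl aldehyde and leaves the silyl enol ether, masking C2 while the ring is functionalised.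

Step 5
Reactants: 7 C2 primary alcohol
Product: 8 C2 tert-butyldimethylsilyl ether
Conditions: TBSCl, imidazole, DMF, rt
Reagents that add atoms: tert-butyldimethylsilyl chloride CC(C)(C)[Si](C)(C)Cl
Why: Standard silylation of a primary alcohol; the enol ether and PMB ether are unaffected.

Step 6
Reactants: 8 C2 silyl ether
Product: 9 cyclohexenone (C12=O, C13=C14)
Conditions: Pd(OAc)2 (1.1 equiv), MeCN, rt → 40 °C
Reagents that add atoms: none
Why: Saegusa–Ito oxidation: the palladium(II) enolate from the enol silane undergoes β-hydride elimination toward C14, the only position carrying a β-hydrogen, and so installs C13=C14.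

Step 7
Reactants: 9 cyclohexenone
Product: 10 dienyl triflate (C11=C12(OTf), C13=C14)
Conditions: KHMDS, THF, −78 °C; PhNTf2, −78 → 0 °C
Reagents that add atoms: N-phenylbis(trifluoromethanesulfonimide) O=S(=O)(N(c1ccccc1)S(=O)(=O)C(F)(F)F)C(F)(F)F
Why: Kinetic enolisation can occur only at C11 (C1 is quaternary, so there is no γ-hydrogen), and O-triflation of the cross-conjugated dienolate gives the dienyl triflate and removes the undefined C11 centre.

Step 8
Reactants: 10 dienyl triflate
Product: 11 cyclohexa-1,3-diene (C11=C12, C13=C14)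
Conditions: Pd(OAc)2 (5 mol %), PPh3, HCO2H, Bu3N, DMF, 60 °C
Reagents that add atoms: none
Why: Palladium-catalysed formate reduction of an enol triflate (oxidative addition, decarboxylation of formate, reductive elimination) replaces OTf by H without moving the double bonds.

Step 9
Reactants: 11 cyclohexadiene
Product: 12 (11S,12R)-cis-diol with C13=C14 retained
Conditions: OsO4 (2 mol %), NMO, acetone/H2O, 0 °C
Reagents that add atoms: N-methylmorpholine N-oxide C[N+]1([O-])CCOCC1; water O
Why: Upjohn dihydroxylation should engage the more electron-rich trisubstituted C11=C12 bond of the diene (C13=C14 is shielded by quaternary C1) from the face anti to the allylic C10 CH2OPMB group, syn addition giving the cis-11,12-diol with Me-20 on the face of Me-15.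

Step 10
Reactants: 12 cis-diol
Product: 13 11,12-acetonide
Conditions: Me2C(OMe)2, PPTS (cat.), CH2Cl2, rt
Reagents that add atoms: 2,2-dimethoxypropane COC(C)(C)OC
Why: Acid-catalysed transketalisation ties the cis-diol into a cis-fused dioxolane.

Step 11
Reactants: 13 acetonide
Product: 14 C2 primary alcohol
Conditions: TBAF, THF, rt
Reagents that add atoms: none
Why: Fluoride cleaves the only silyl ether present.

Step 12
Reactants: 14 C2 primary alcohol
Product: 15 C2 aldehyde
Conditions: Dess–Martin periodinane, NaHCO3, CH2Cl2, 0 °C → rt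
Reagents that add atoms: none
Why: Dess–Martin oxidation of the neopentyl alcohol gives a non-enolisable aldehyde.

Step 13
Reactants: 15 C2 aldehyde; 16 allyl methoxymethyl ether
Product: 18 (2R,3R)-homoallylic alcohol (C2-OH; C3-OMOM; vinyl), via Z-alkoxyallylborane 17 (not isolated)
Conditions: 16, s-BuLi, THF, −78 °C; (−)-Ipc2BOMe; BF3·OEt2; then 15, −78 °C → rt; NaOH, H2O2
Reagents that add atoms: none
Why: (Z)-γ-Alkoxyallylboration through a closed chair transition state converts the Z enol ether geometry into the 2,3-syn relationship, and the (+)-α-pinene-derived boron ligands direct attack to the si face of the aldehyde, so C2 and C3 are set by the reagent.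

Step 14
Reactants: 18 homoallylic alcohol
Product: 19 C2 triethylsilyl ether
Conditions: TESOTf, 2,6-lutidine, CH2Cl2, −78 °C
Reagents that add atoms: triethylsilyl triflate CC[Si](CC)(CC)OS(=O)(=O)C(F)(F)F
Why: The silyl triflate silylates the hindered neopentyl secondary alcohol; no stereocentre is touched.

Step 15
Reactants: 19 C2 silyl ether
Product: 21 C4 aldehyde, via 1,2-diol 20 (not isolated)
Conditions: OsO4 (cat.), NaIO4, 2,6-lutidine, dioxane/H2O, rt
Reagents that add atoms: sodium periodate [Na+].[O-]I(=O)(=O)=O; water O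
Why: Lemieux–Johnson cleavage: osmylation should select the monosubstituted vinyl group over the hindered, allylically oxygenated cis ring alkene, and periodate cleaves the diol to the aldehyde under lutidine buffering without epimerising C3.

Step 16
Reactants: 22 propyne; 23 tributyl(trimethylsilyl)stannane
Product: 24 (Z)-trimethyl[2-(tributylstannyl)prop-1-enyl]silane
Conditions: Pd(PPh3)4 (2 mol %), THF, 65 °C, sealed tube
Reagents that add atoms: none
Why: Palladium(0)-catalysed silylstannation of a terminal alkyne adds Si–Sn syn with tin on the internal carbon, fixing the cis Sn/Si geometry that becomes the Z C5=C6 bond.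

Step 17
Reactants: 21 C4 aldehyde; 24 stannylsilane
Product: 26 (4S)-allylic alcohol bearing the Z-vinylsilane, via alkenylmagnesium bromide 25 (not isolated)
Conditions: 24, MeLi, THF, −78 → −20 °C; MgBr2·OEt2; then 21 (precomplexed with MgBr2·OEt2, CH2Cl2), −78 °C
Reagents that add atoms: none
Why: Tin–lithium exchange and transmetalation proceed with retention, and Cram-chelate addition (magnesium bridging the aldehyde oxygen and the C3 MOM ether, the C2 silyl ether not chelating) should deliver the alkenyl group to give the 3,4-syn alcohol.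

Step 18
Reactants: 26 allylic alcohol
Product: 27 C4 tert-butyldimethylsilyl ether
Conditions: TBSOTf, 2,6-lutidine, CH2Cl2, −78 → 0 °C
Reagents that add atoms: tert-butyldimethylsilyl triflate CC(C)(C)[Si](C)(C)OS(=O)(=O)C(F)(F)F
Why: Standard silylation of a secondary allylic alcohol.

Step 19
Reactants: 27 vinylsilane
Product: 28 (Z)-vinyl iodide (C6–I cis to C4)
Conditions: NIS, ClCH2CN/MeCN, 0 °C, dark
Reagents that add atoms: N-iodosuccinimide O=C1CCC(=O)N1I
Why: Iododesilylation (ipso attack of I+ at the silicon-bearing carbon, then loss of silicon from the β-silyl cation) proceeds with retention in nitrile solvent and gives the Z iodide.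

Step 20
Reactants: 28 vinyl iodide
Product: 29 C9 primary alcohol
Conditions: DDQ, CH2Cl2/pH 7 buffer, 0 °C
Reagents that add atoms: none
Why: Oxidative cleavage of the only PMB ether present; MOM, silyl ethers, acetonide and vinyl iodide are inert to DDQ.

Step 21
Reactants: 29 C9 primary alcohol
Product: 30 C9 aldehyde
Conditions: Dess–Martin periodinane, NaHCO3, CH2Cl2, 0 °C
Reagents that add atoms: none
Why: Buffered Dess–Martin oxidation gives the aldehyde, which is used at once so that C10 does not epimerise.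

Step 22
Reactants: 30 C9 aldehyde; 31 allyl 4-methoxybenzyl ether
Product: 33 (8R,9R)-homoallylic alcohol (C9-OH; C8-OPMB; vinyl), via Z-alkoxyallylborane 32 (not isolated)
Conditions: 31, s-BuLi, THF, −78 °C; (−)-Ipc2BOMe; BF3·OEt2; then 30, −78 → −20 °C; NaOH, H2O2
Reagents that add atoms: none
Why: A second (Z)-γ-alkoxyallylboration sets C9 by reagent control (si face, overriding the uncertain bias of the hindered ring aldehyde) and gives a syn C8 ether that serves only as a masked ketone.

Step 23
Reactants: 33 homoallylic alcohol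
Product: 34 C9 triethylsilyl ether
Conditions: TESOTf, 2,6-lutidine, CH2Cl2, −78 → 0 °C
Reagents that add atoms: triethylsilyl triflate CC[Si](CC)(CC)OS(=O)(=O)C(F)(F)F
Why: Silylation of a hindered secondary alcohol with the silyl triflate.

Step 24
Reactants: 34 C9 silyl ether
Product: 36 C7 aldehyde, via 1,2-diol 35 (not isolated)
Conditions: OsO4 (cat.), NaIO4, 2,6-lutidine, dioxane/H2O, rt
Reagents that add atoms: sodium periodate [Na+].[O-]I(=O)(=O)=O; water O
Why: Lemieux–Johnson cleavage of the terminal vinyl group; the iodine-bearing trisubstituted alkene and the hindered ring alkene are much poorer osmylation substrates.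

Step 25
Reactants: 36 C7 aldehyde
Product: 37 ten-membered (7R)-allylic alcohol (ring C1–C10 closed at C6–C7)
Conditions: CrCl2 (10 equiv), NiCl2 (1 mol %), DMSO/THF, 3 mM, rt
Reagents that add atoms: none
Why: Intramolecular Nozaki–Hiyama–Kishi coupling, in which the alkenylchromium(III) formed at C6 with retention of the Z geometry adds only to the aldehyde, the cis alkene and the trans arms on the cyclohexene holding the termini within reach at high dilution; a Felkin–Anh/Cornforth arrangement of the C8 ether under non-chelating chromium(III) should favour the 7,8-anti (7R) alcohol.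

Step 26
Reactants: 37 (7R)-allylic alcohol; 38 (S)-2-bromopropanoic acid
Product: 39 (7S)-2-bromopropanoate
Conditions: PPh3, DIAD (betaine preformed), toluene, 0 °C → rt
Reagents that add atoms: none
Why: Mitsunobu esterification displaces the oxyphosphonium group at allylic C7 with inversion (SN2′ at the fully substituted C5 is disfavoured); the configuration of the bromine-bearing carbon is immaterial because it becomes the enolate carbon in step 29.

Step 27
Reactants: 39 bromopropanoate
Product: 40 C8 alcohol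
Conditions: DDQ, CH2Cl2/pH 7 buffer, 0 °C → rt
Reagents that add atoms: none
Why: DDQ removes the single PMB ether under neutral conditions that tolerate the α-bromo ester and suppress 7→8 acyl migration.

Step 28
Reactants: 40 C8 alcohol
Product: 41 ten-membered 8-ketone carrying the C7 (S)-2-bromopropanoate (C2,C9-OTES; C3-OMOM; C4-OTBS; 11,12-acetonide)
Conditions: Dess–Martin periodinane, NaHCO3, CH2Cl2, 0 °C → rt
Reagents that add atoms: none
Why: Buffered Dess–Martin oxidation gives the α-acyloxy ketone without epimerising C7 or C9.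

Step 29
Reactants: 41 8-ketone bromopropanoate
Product: 43 β-hydroxy γ-lactone (8S; C17 methyl epimer as drawn), via zinc enolate 42 (not isolated)
Conditions: Zn dust (activated with TMSCl/1,2-dibromoethane), THF, 0.01 M, 25 → 50 °C; then H2O (pH 7)
Reagents that add atoms: none
Why: Zinc inserts into the C–Br bond, far faster than any electron transfer to the α-acyloxy ketone, giving a Reformatsky reagent held on O7 whose α-carbon C17 adds to the C8 carbonyl; protonation of the zinc aldolate gives 43. The closest known reaction type is the intramolecular Reformatsky cyclisation of 2-bromoacyl esters of α-hydroxy ketones to β-hydroxy-γ-butyrolactones. The five-membered ring closes by 5-exo-trig attack on the carbonyl with the enolate in the enolendo orientation, a mode tolerated here because the nucleophile is delivered from a carbon–zinc bond and not through a rigid in-plane enolate. C8 is controlled by C7 through the short tether together with the ten-membered ring, which should keep C6–C7–C8–C9 transoid and so present the carbonyl face that gives the trans-fused lactone (H-7 and 8-OH trans); zinc aldolates can revert on warming, so the closure can also settle on this isomer, which is expected to be the more stable one. C17 forms as one methyl epimer or a mixture, which does not matter because it is made planar again in step 30. The step needs chemoselectivity for C–Br insertion and no enolisation at C7–H or C9–H, which the neutral, weakly basic zinc enolate and the absence of other electrophiles should secure.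

Step 30
Reactants: 43 β-hydroxy γ-lactone
Product: 45 8,17-diol lactone (17S), via dilithium alkoxide enolate 44 (not isolated)
Conditions: LDA (2.5 equiv), THF, −78 → −40 °C; 2-(phenylsulfonyl)-3-phenyloxaziridine, −78 °C; then H2O
Reagents that add atoms: 2-(phenylsulfonyl)-3-phenyloxaziridine O=S(=O)(c1ccccc1)N1OC1c1ccccc1
Why: Enolate hydroxylation of a β-hydroxy lactone dianion (as in trans-selective alkylations of β-hydroxy-γ-butyrolactone dianions), in which the solvated lithium alkoxide on C8 should block its own face so that the N-sulfonyloxaziridine transfers oxygen to C17 anti to O8, giving the trans-8,17-diol; no other ester is present yet to be enolised.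

Step 31
Reactants: 45 8,17-diol lactone
Product: 46 C2,C9-diol (C4-OTBS retained)
Conditions: HF·pyridine, pyridine, THF, 0 °C
Reagents that add atoms: none
Why: Buffered HF·pyridine cleaves the two triethylsilyl ethers much faster than the tert-butyldimethylsilyl ether and leaves MOM and acetonide untouched.

Step 32
Reactants: 46 C2,C9-diol
Product: 47 C2,C9-diacetate
Conditions: Ac2O, pyridine, DMAP (cat.), CH2Cl2, 0 °C → rt
Reagents that add atoms: acetic anhydride CC(=O)OC(C)=O
Why: Acylation of the two secondary alcohols; the tertiary C8 and C17 hydroxyls should be too hindered to react under these mild conditions.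

Step 33
Reactants: 47 diacetate
Product: 48 C4 alcohol
Conditions: HF·pyridine, THF, rt
Reagents that add atoms: none
Why: Fluoride-mediated cleavage of the remaining silyl ether; acetates and lactone are stable, and C3 is still protected so no acyl group can migrate to it.

Step 34
Reactants: 48 C4 alcohol
Product: 49 C4 hexanoate (C3-OMOM; 11,12-acetonide)
Conditions: hexanoyl chloride, pyridine, DMAP (cat.), CH2Cl2, 0 °C
Reagents that add atoms: hexanoyl chloride CCCCCC(=O)Cl
Why: DMAP-catalysed acylation of the only free secondary (allylic) alcohol; the tertiary alcohols again stay free.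

Step 35
Reactants: 49 C4 hexanoate
Product: 50 CNP0153048.1
Conditions: Me2BBr, CH2Cl2, −78 °C; then THF/aq NaHCO3
Reagents that add atoms: none
Why: Bromodimethylborane cleaves acetal-type groups (MOM ether and isopropylidene ketal) at −78 °C by boron coordination and bromide attack at the acetal carbon, conditions under which carboxylic esters, the lactone and both alkenes should be inert, releasing the C3 alcohol and the 11,12-diol.

**Compound list**

1 | 2-[(4-methoxybenzyl)oxy]acetaldehyde | O=CCOCc1ccc(OC)cc1 | starting material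
2 | 2-(triphenylphosphoranylidene)propanal | CC(C=O)=P(c1ccccc1)(c1ccccc1)c1ccccc1 | starting material
3 | (E)-4-[(4-methoxybenzyl)oxy]-2-methylbut-2-enal | O=C/C(C)=C/COCc1ccc(OC)cc1 | intermediate
4 | pent-1-en-3-one | CCC(=O)C=C | starting material
5 | (Z)-3-(tert-butyldimethylsilyloxy)penta-1,3-diene | C/C=C(\O[Si](C)(C)C(C)(C)C)C=C | intermediate
6 | Diels–Alder adduct (1S,10S), C2 aldehyde, C12 silyl enol ether, C11 epimers | COc1ccc(COC[C@H]2C(C)C(O[Si](C)(C)C(C)(C)C)=CC[C@]2(C)C=O)cc1 | intermediate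
7 | C2 primary alcohol of 6 | COc1ccc(COC[C@H]2C(C)C(O[Si](C)(C)C(C)(C)C)=CC[C@]2(C)CO)cc1 | intermediate
8 | C2 O-TBS ether of 7 | COc1ccc(COC[C@H]2C(C)C(O[Si](C)(C)C(C)(C)C)=CC[C@]2(C)CO[Si](C)(C)C(C)(C)C)cc1 | intermediate
9 | cyclohexenone (C12=O, C13=C14) | COc1ccc(COC[C@H]2C(C)C(=O)C=C[C@]2(C)CO[Si](C)(C)C(C)(C)C)cc1 | intermediate
10 | dienyl triflate (C11=C12(OTf), C13=C14) | COc1ccc(COC[C@H]2C(C)=C(OS(=O)(=O)C(F)(F)F)C=C[C@]2(C)CO[Si](C)(C)C(C)(C)C)cc1 | intermediate
11 | cyclohexa-1,3-diene (C11=C12, C13=C14) | COc1ccc(COC[C@H]2C(C)=CC=C[C@]2(C)CO[Si](C)(C)C(C)(C)C)cc1 | intermediate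
12 | (11S,12R)-cis-diol | COc1ccc(COC[C@H]2[C@](C)(O)[C@H](O)C=C[C@]2(C)CO[Si](C)(C)C(C)(C)C)cc1 | intermediate
13 | 11,12-acetonide | COc1ccc(COC[C@H]2[C@]3(C)OC(C)(C)O[C@@H]3C=C[C@]2(C)CO[Si](C)(C)C(C)(C)C)cc1 | intermediate
14 | C2 primary alcohol (acetonide) | COc1ccc(COC[C@H]2[C@]3(C)OC(C)(C)O[C@@H]3C=C[C@]2(C)CO)cc1 | intermediate
15 | C2 aldehyde (acetonide) | COc1ccc(COC[C@H]2[C@]3(C)OC(C)(C)O[C@@H]3C=C[C@]2(C)C=O)cc1 | intermediate
16 | allyl methoxymethyl ether | C=CCOCOC | starting material
17 | (Z)-[3-(methoxymethoxy)allyl]diisopinocampheylborane | COCO/C=C\CB([C@@H]1C[C@@H]2C[C@H]([C@H]1C)C2(C)C)[C@@H]1C[C@@H]2C[C@H]([C@H]1C)C2(C)C | intermediate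
18 | (2R,3R)-homoallylic alcohol, C2-OH, C3-OMOM, C4 vinyl | COc1ccc(COC[C@H]2[C@]3(C)OC(C)(C)O[C@@H]3C=C[C@]2(C)[C@@H](O)[C@H](OCOC)C=C)cc1 | intermediate
19 | C2 O-TES ether of 18 | COc1ccc(COC[C@H]2[C@]3(C)OC(C)(C)O[C@@H]3C=C[C@]2(C)[C@@H](O[Si](CC)(CC)CC)[C@H](OCOC)C=C)cc1 | intermediate
20 | 1,2-diol from the vinyl group of 19 (carbinol epimers) | COc1ccc(COC[C@H]2[C@]3(C)OC(C)(C)O[C@@H]3C=C[C@]2(C)[C@@H](O[Si](CC)(CC)CC)[C@H](OCOC)C(O)CO)cc1 | intermediate
21 | C4 aldehyde | COc1ccc(COC[C@H]2[C@]3(C)OC(C)(C)O[C@@H]3C=C[C@]2(C)[C@@H](O[Si](CC)(CC)CC)[C@H](OCOC)C=O)cc1 | intermediate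
22 | propyne | CC#C | starting material
23 | tributyl(trimethylsilyl)stannane | CCCC[Sn](CCCC)(CCCC)[Si](C)(C)C | starting material
24 | (Z)-trimethyl[2-(tributylstannyl)prop-1-enyl]silane | C/C([Sn](CCCC)(CCCC)CCCC)=C/[Si](C)(C)C | intermediate
25 | (Z)-[1-(trimethylsilyl)prop-1-en-2-yl]magnesium bromide | C/C([Mg]Br)=C/[Si](C)(C)C | intermediate
26 | (4S)-allylic alcohol with Z-vinylsilane (C5=C6) | COc1ccc(COC[C@H]2[C@]3(C)OC(C)(C)O[C@@H]3C=C[C@]2(C)[C@@H](O[Si](CC)(CC)CC)[C@H](OCOC)[C@@H](O)/C(C)=C\[Si](C)(C)C)cc1 | intermediate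
27 | C4 O-TBS ether of 26 | COc1ccc(COC[C@H]2[C@]3(C)OC(C)(C)O[C@@H]3C=C[C@]2(C)[C@@H](O[Si](CC)(CC)CC)[C@H](OCOC)[C@@H](O[Si](C)(C)C(C)(C)C)/C(C)=C\[Si](C)(C)C)cc1 | intermediate
28 | (Z)-vinyl iodide | COc1ccc(COC[C@H]2[C@]3(C)OC(C)(C)O[C@@H]3C=C[C@]2(C)[C@@H](O[Si](CC)(CC)CC)[C@H](OCOC)[C@@H](O[Si](C)(C)C(C)(C)C)/C(C)=C\I)cc1 | intermediate
29 | C9 primary alcohol | OC[C@H]1[C@]2(C)OC(C)(C)O[C@@H]2C=C[C@]1(C)[C@@H](O[Si](CC)(CC)CC)[C@H](OCOC)[C@@H](O[Si](C)(C)C(C)(C)C)/C(C)=C\I | intermediate
30 | C9 aldehyde | O=C[C@H]1[C@]2(C)OC(C)(C)O[C@@H]2C=C[C@]1(C)[C@@H](O[Si](CC)(CC)CC)[C@H](OCOC)[C@@H](O[Si](C)(C)C(C)(C)C)/C(C)=C\I | intermediate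
31 | allyl 4-methoxybenzyl ether | C=CCOCc1ccc(OC)cc1 | starting material
32 | (Z)-[3-(4-methoxybenzyloxy)allyl]diisopinocampheylborane | COc1ccc(CO/C=C\CB([C@@H]2C[C@@H]3C[C@H]([C@H]2C)C3(C)C)[C@@H]2C[C@@H]3C[C@H]([C@H]2C)C3(C)C)cc1 | intermediate
33 | (8R,9R)-homoallylic alcohol, C9-OH, C8-OPMB, C7 vinyl | C=C[C@@H](OCc1ccc(OC)cc1)[C@H](O)[C@H]1[C@]2(C)OC(C)(C)O[C@@H]2C=C[C@]1(C)[C@@H](O[Si](CC)(CC)CC)[C@H](OCOC)[C@@H](O[Si](C)(C)C(C)(C)C)/C(C)=C\I | intermediate
34 | C9 O-TES ether of 33 | C=C[C@@H](OCc1ccc(OC)cc1)[C@H](O[Si](CC)(CC)CC)[C@H]1[C@]2(C)OC(C)(C)O[C@@H]2C=C[C@]1(C)[C@@H](O[Si](CC)(CC)CC)[C@H](OCOC)[C@@H](O[Si](C)(C)C(C)(C)C)/C(C)=C\I | intermediate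
35 | 1,2-diol from the vinyl group of 34 (carbinol epimers) | OCC(O)[C@@H](OCc1ccc(OC)cc1)[C@H](O[Si](CC)(CC)CC)[C@H]1[C@]2(C)OC(C)(C)O[C@@H]2C=C[C@]1(C)[C@@H](O[Si](CC)(CC)CC)[C@H](OCOC)[C@@H](O[Si](C)(C)C(C)(C)C)/C(C)=C\I | intermediate
36 | C7 aldehyde (cyclisation substrate) | O=C[C@@H](OCc1ccc(OC)cc1)[C@H](O[Si](CC)(CC)CC)[C@H]1[C@]2(C)OC(C)(C)O[C@@H]2C=C[C@]1(C)[C@@H](O[Si](CC)(CC)CC)[C@H](OCOC)[C@@H](O[Si](C)(C)C(C)(C)C)/C(C)=C\I | intermediate
37 | ten-membered (7R)-allylic alcohol, C8-OPMB | CC(C)(C)[Si](C)(C)O[C@H]1/C(C)=C\[C@@H](O)[C@@H](OCc4ccc(OC)cc4)[C@H](O[Si](CC)(CC)CC)[C@H]2[C@]3(C)OC(C)(C)O[C@@H]3C=C[C@]2(C)[C@@H](O[Si](CC)(CC)CC)[C@@H]1OCOC | intermediate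
38 | (S)-2-bromopropanoic acid | C[C@H](Br)C(=O)O | starting material
39 | (7S)-2-bromopropanoate, C8-OPMB | CC(C)(C)[Si](C)(C)O[C@H]1/C(C)=C\[C@H](OC(=O)[C@H](C)Br)[C@@H](OCc4ccc(OC)cc4)[C@H](O[Si](CC)(CC)CC)[C@H]2[C@]3(C)OC(C)(C)O[C@@H]3C=C[C@]2(C)[C@@H](O[Si](CC)(CC)CC)[C@@H]1OCOC | intermediate
40 | C8 alcohol | CC(C)(C)[Si](C)(C)O[C@H]1/C(C)=C\[C@H](OC(=O)[C@H](C)Br)[C@@H](O)[C@H](O[Si](CC)(CC)CC)[C@H]2[C@]3(C)OC(C)(C)O[C@@H]3C=C[C@]2(C)[C@@H](O[Si](CC)(CC)CC)[C@@H]1OCOC | intermediate
41 | ten-membered 8-ketone with C7 (S)-2-bromopropanoate (key-step precursor) | CC(C)(C)[Si](C)(C)O[C@H]1/C(C)=C\[C@H](OC(=O)[C@H](C)Br)C(=O)[C@H](O[Si](CC)(CC)CC)[C@H]2[C@]3(C)OC(C)(C)O[C@@H]3C=C[C@]2(C)[C@@H](O[Si](CC)(CC)CC)[C@@H]1OCOC | intermediate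
42 | bromozinc enolate of the C7 propanoate | CC(C)(C)[Si](C)(C)O[C@H]1/C(C)=C\[C@H](OC(O[Zn]Br)=CC)C(=O)[C@H](O[Si](CC)(CC)CC)[C@H]2[C@]3(C)OC(C)(C)O[C@@H]3C=C[C@]2(C)[C@@H](O[Si](CC)(CC)CC)[C@@H]1OCOC | intermediate
43 | β-hydroxy γ-lactone (8S; key-step product) | CC(C)(C)[Si](C)(C)O[C@H]1/C(C)=C\[C@@H]2OC(=O)[C@H](C)[C@@]2(O)[C@H](O[Si](CC)(CC)CC)[C@H]2[C@]3(C)OC(C)(C)O[C@@H]3C=C[C@]2(C)[C@@H](O[Si](CC)(CC)CC)[C@@H]1OCOC | intermediate
44 | dilithium C8-alkoxide lactone enolate | CC(C)(C)[Si](C)(C)O[C@H]1/C(C)=C\[C@@H]2OC(O[Li])=C(C)[C@@]2(O[Li])[C@H](O[Si](CC)(CC)CC)[C@H]2[C@]3(C)OC(C)(C)O[C@@H]3C=C[C@]2(C)[C@@H](O[Si](CC)(CC)CC)[C@@H]1OCOC | intermediate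
45 | 8,17-diol lactone (8S,17S) | CC(C)(C)[Si](C)(C)O[C@H]1/C(C)=C\[C@@H]2OC(=O)[C@@](C)(O)[C@@]2(O)[C@H](O[Si](CC)(CC)CC)[C@H]2[C@]3(C)OC(C)(C)O[C@@H]3C=C[C@]2(C)[C@@H](O[Si](CC)(CC)CC)[C@@H]1OCOC | intermediate
46 | C2,C9-diol (C4-OTBS) | CC(C)(C)[Si](C)(C)O[C@H]1/C(C)=C\[C@@H]2OC(=O)[C@@](C)(O)[C@@]2(O)[C@H](O)[C@H]2[C@]3(C)OC(C)(C)O[C@@H]3C=C[C@]2(C)[C@@H](O)[C@@H]1OCOC | intermediate
47 | C2,C9-diacetate (C4-OTBS) | CC(C)(C)[Si](C)(C)O[C@H]1/C(C)=C\[C@@H]2OC(=O)[C@@](C)(O)[C@@]2(O)[C@H](OC(C)=O)[C@H]2[C@]3(C)OC(C)(C)O[C@@H]3C=C[C@]2(C)[C@@H](OC(C)=O)[C@@H]1OCOC | intermediate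
48 | C4 alcohol | O[C@H]1/C(C)=C\[C@@H]2OC(=O)[C@@](C)(O)[C@@]2(O)[C@H](OC(C)=O)[C@H]2[C@]3(C)OC(C)(C)O[C@@H]3C=C[C@]2(C)[C@@H](OC(C)=O)[C@@H]1OCOC | intermediate
49 | C4 hexanoate (C3-OMOM, 11,12-acetonide) | CCCCCC(=O)O[C@H]1/C(C)=C\[C@@H]2OC(=O)[C@@](C)(O)[C@@]2(O)[C@H](OC(C)=O)[C@H]2[C@]3(C)OC(C)(C)O[C@@H]3C=C[C@]2(C)[C@@H](OC(C)=O)[C@@H]1OCOC | intermediate
50 | CNP0153048.1 (1S,2R,3R,4S,5Z,7S,8S,9R,10S,11S,12R,17S; briarane numbering) | CCCCCC(=O)O[C@H]1/C(C)=C\[C@@H]2OC(=O)[C@@](C)(O)[C@@]2(O)[C@H](OC(C)=O)[C@H]2[C@](C)(O)[C@H](O)C=C[C@]2(C)[C@@H](OC(C)=O)[C@@H]1O | target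

**Step count and risks**

Total: 35 steps. Longest linear sequence: 33 steps (1 → 3 → 6 → … → 50; steps 2 and 16 are branches).

Steps most likely to fail:

1. Step 29 (key step). The closure may take the other carbonyl face under kinetic control (cis-fused lactone), or electron transfer to the α-acyloxy ketone may compete and expel the C7 ester. Fallback: from 41 directly to 43 with samarium(II) iodide (2.1 equiv, THF, −78 °C). This changes the metal and the control regime: the C–Br bond is reduced at once, and a samarium(III) enolate chelated to the ketone oxygen closes irreversibly at low temperature instead of through a reversible zinc aldolate. This fallback makes no new compound (F0).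

2. Step 25. Facial selectivity in the ring-closing addition may be poor or reversed, because the acyclic model is not binding in a medium ring. Fallback: starting from 36, if the closure favours the 7,8-syn face, the C7-epimeric (7S)-alcohol F1 is not inverted but esterified with retention (38, DIC, DMAP cat., CH2Cl2, 0 °C), which rejoins the route at 39. A mixture would be separated and each epimer taken on by its own esterification (inversion for 37, retention for F1).

3. Step 30. Oxygen may be delivered to the wrong face of the enolate (syn to O8, cis-diol), or the β-alkoxide may open by retro-aldol. Fallback: from 43, LDA/TMSCl (2.5 equiv each, THF, −78 °C) gives the C8-O-silylated silyl ketene acetal F2. Its neutral Rubottom-type epoxidation with dimethyldioxirane (acetone/CH2Cl2, −78 °C) should occur anti to the now bulky C8 silyl ether, and mild desilylation (citric acid, MeOH) returns to the route at 45.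

**Further compounds**

F0 | step 29 | none | none
F1 | step 25 | ten-membered (7S)-allylic alcohol, C7 epimer of 37 | CC(C)(C)[Si](C)(C)O[C@H]1/C(C)=C\[C@H](O)[C@@H](OCc4ccc(OC)cc4)[C@H](O[Si](CC)(CC)CC)[C@H]2[C@]3(C)OC(C)(C)O[C@@H]3C=C[C@]2(C)[C@@H](O[Si](CC)(CC)CC)[C@@H]1OCOC
F2 | step 30 | C8-O-trimethylsilyl lactone trimethylsilyl ketene acetal | CC(C)(C)[Si](C)(C)O[C@H]1/C(C)=C\[C@@H]2OC(O[Si](C)(C)C)=C(C)[C@@]2(O[Si](C)(C)C)[C@H](O[Si](CC)(CC)CC)[C@H]2[C@]3(C)OC(C)(C)O[C@@H]3C=C[C@]2(C)[C@@H](O[Si](CC)(CC)CC)[C@@H]1OCOC
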